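(The runs are calculated on assumed constants, noise included.)

- At the reading time of 1.00 h, the autumn and midnight runs give their highest reading of complex with two exchanged, and among the charges they differ from this flask in leaving ligand.

| flask | starting complex | incoming ligand | leaving ligand | remark | time |
|---|---|---|---|---|---|
| autumn | 10 mM | 0.90 equiv | 1 equiv | run made earlier |  |
| midnight | 10 mM | 0.90 equiv | 4 equiv | run made earlier |  |
| spring | 15 mM | 0.90 equiv | 2 equiv | run made earlier |  |
| flask | 10 mM | 0.900 equiv | 2.00 equiv |  | 20 h |

- autumn (time / h: complex with two exchanged / %): 0.250: 12.3; 1.00: 25.1; 4.00: 9.4; 15.0: 1.3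
- midnight (time / h: complex with two exchanged / %): 0.250: 11.2; 1.00: 23.4; 4.00: 8.8; 15.0: 0
- spring (time / h: complex with two exchanged / %): 0.250: 17.8; 1.00: 26.2; 4.00: 6.0; 15.0: 0

(each reading ± 1 percentage point)

* time, not beyond 20 h, at which the flask holds most complex with two exchanged
* the amount of complex with two exchanged, in percent of the starting complex charged, at that time

- a reading or a percentage of leaving ligand counts all its forms, free or not

- My bench rule is that a flask differing from two runs in one charge, with that charge lying between theirs, reads near their mean at a shared reading time, so with 2.00 equiv of leaving ligand, between 1 equiv and 4 equiv, I expect 24.2% in this flask at 1.00 h; that mean stands 0.85 percentage points from either reading, less than the scatter of 1 point.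
- The rule stops at the time axis, because the reading times on either side of 1.00 h stand a factor of 4.00 from it, so I commit to a peak near 1.00 h and no finer.
- Each complex with two exchanged takes up two incoming ligands, so incoming ligand is the limiting reagent here, and dividing its charge by two gives the ceiling, C = 0.450 equiv of starting complex.
- I call φ the share of that ceiling reached at the peak; my mean, taken as the peak height, gives φ = 0.539.
- The forecast gives 1.3 h and 26.5%, on the ground that “Every reading falls on one curve if time is scaled by concentration”; my height is lower and my time earlier.
- The flask peaks at 1.01 h with 24.1%.

    starting complex + incoming ligand → leaving ligand + complex with one exchanged (k = 0.0420 M⁻¹ s⁻¹)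
    complex with one exchanged + incoming ligand → leaving ligand + complex with two exchanged (k = 0.230 M⁻¹ s⁻¹)
    complex with two exchanged + incoming ligand → leaving ligand + complex with three exchanged (k = 0.00530 M⁻¹ s⁻¹)
    complex with three exchanged + incoming ligand → leaving ligand + complex with four exchanged (k = 0.0230 M⁻¹ s⁻¹)
    crystals ⇌ leaving ligand, rate k5*(cs5 - [leaving ligand]) while solid is left; crystals form when [leaving ligand] > cs5 (solubility = 5.70 mM, k = 0.00970 s⁻¹)
    leaving ligand + complex with two exchanged → side product (k = 0.0220 M⁻¹ s⁻¹)

- Taken alone, with the other concentrations as charged, the loss of complex with two exchanged to side product has a half-life of 0.44 h, shorter than the 4.0 h of its step to complex with three exchanged. In this flask φ comes to 0.536. A neighbouring flask charged with 0.230 equiv of incoming ligand has a ceiling of 0.115 equiv, on which my φ gives 6.20%; that flask gives 3.99%, a φ of 0.347.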